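Ring B is a 1,4-dioxygenated benzene: O-2′ and O-5′ are para, C1′ (bonded to C2 of the chromone) sits ortho to O-2′, and the 4′-methoxy sits ortho to O-5′. This is the 4-alkoxyphenol pattern of a Dötz benzannulation, so ring B is disconnected into a terminal alkyne on C2 of ring C, a chromium (benzyloxy)(1-methoxyvinyl)carbene and one CO. In one operation the step closes ring B, forms C5′–C6′, C1′–C2′ and C2′–C3′, and delivers the three B-ring oxygens already differentiated (free 2′-OH, 5′-OBn, 4′-OMe). Its precursor is 5-benzyloxy-2-ethynyl-6,7,8-trimethoxychromone; one hydrogenolysis then ends the route.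

Key step: step 11

Assumption: ring A carries five oxygens (O1 and those on C5 to C8), so it is drawn from the stock chemical 2,6-dimethoxy-1,4-benzoquinone, which reaches a pentaoxygenated arene in two steps; C2 and the inner alkyne carbon come from ethyl diethoxyacetate.

Step 1
Reactants: 1 2,6-dimethoxy-1,4-benzoquinone
Product: 2 3,5-dimethoxybenzene-1,2,4-triyl triacetate
Conditions: Ac2O, H2SO4 (cat.), rt → 45 °C
Reagents that add atoms: acetic anhydride, CC(=O)OC(C)=O
Why: Thiele–Winter acetoxylation, in which acid-promoted conjugate addition of acetate to one of the two equivalent unsubstituted quinone carbons, enolisation and O-acetylation should give the 1,2,4-triacetate as the only regioisomer.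

Step 2
Reactants: 2 3,5-dimethoxybenzene-1,2,4-triyl triacetate
Product: 4 pentamethoxybenzene, via 3,5-dimethoxybenzene-1,2,4-triol 3 (not isolated)
Conditions: NaOH, MeOH–H2O, Na2S2O4 (cat.), N2, 0 °C → rt; then Me2SO4, NaOH, 0 → 60 °C
Reagents that add atoms: dimethyl sulfate, COS(=O)(=O)OC
Why: One-pot saponification of the three aryl acetates and Williamson O-methylation of the resulting triphenoxide should give the pentamethyl ether, with dithionite and nitrogen protecting the oxidation-prone triol 3.

Step 3
Reactants: 4 pentamethoxybenzene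
Product: 5 1-(2-hydroxy-3,4,5,6-tetramethoxyphenyl)ethan-1-one
Conditions: AcCl, AlCl3, Et2O, 0 °C → rt; then aq. HCl
Reagents that add atoms: acetyl chloride, CC(Cl)=O
Why: Friedel–Crafts acylation at the only unsubstituted ring carbon, followed in the same pot by chelation-directed AlCl3 cleavage of one of the two equivalent methyl ethers ortho to the new ketone, should give the hydrogen-bonded ortho-hydroxyacetophenone.

Step 4
Reactants: 5 1-(2-hydroxy-3,4,5,6-tetramethoxyphenyl)ethan-1-one
Product: 6 1-(2,6-dihydroxy-3,4,5-trimethoxyphenyl)ethan-1-one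
Conditions: BCl3 (2.5 equiv), CH2Cl2, −78 → 0 °C; then H2O
Reagents that add atoms: none
Why: Chelation-controlled Lewis acid O-demethylation, in which boron bound to the ketone oxygen reaches only the remaining ortho methoxy group and chloride removes its methyl at low temperature while the three non-chelating methyl ethers stay, should give the mirror-symmetric diol.

Step 5
Reactants: 6 1-(2,6-dihydroxy-3,4,5-trimethoxyphenyl)ethan-1-one
Product: 7 1-[2-(benzyloxy)-6-hydroxy-3,4,5-trimethoxyphenyl]ethan-1-one
Conditions: BnBr (1.0 equiv), K2CO3, acetone, reflux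
Reagents that add atoms: benzyl bromide, BrCc1ccccc1
Why: Williamson mono-etherification, in which the two hydroxyls of 6 are equivalent so that only one mono-ether can form, and the surviving hydroxyl is held in a hydrogen bond to the ketone, which slows a second benzylation.

Step 6
Reactants: 7 1-[2-(benzyloxy)-6-hydroxy-3,4,5-trimethoxyphenyl]ethan-1-one; 8 ethyl diethoxyacetate
Product: 9 1-[2-(benzyloxy)-6-hydroxy-3,4,5-trimethoxyphenyl]-4,4-diethoxybutane-1,3-dione
Conditions: NaH (3 equiv), THF, 0 °C → reflux; then aq. HCl, 0 °C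
Reagents that add atoms: none
Why: Crossed Claisen condensation, in which the phenoxide–enolate dianion of 7 is C-acylated by the inductively activated ester 8, which does not self-condense, and the product is drained from the equilibrium as its diketonate.

Step 7
Reactants: 9 1-[2-(benzyloxy)-6-hydroxy-3,4,5-trimethoxyphenyl]-4,4-diethoxybutane-1,3-dione
Product: 11 5-(benzyloxy)-6,7,8-trimethoxy-4-oxo-4H-chromene-2-carbaldehyde, via 2-(diethoxymethyl)chromone acetal 10 (not isolated)
Conditions: p-TsOH·H2O (cat.), toluene, 80 °C; then 2 M aq. HCl–THF, 45 °C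
Reagents that add atoms: water, O
Why: Acid-catalysed cyclodehydration of the ortho-hydroxyaryl 1,3-diketone (phenol onto the distal ketone, then loss of water) builds the pyranone ring, and dilute aqueous acid then hydrolyses the diethyl acetal under conditions that a benzyl aryl ether should survive.

Step 8
Reactants: 11 5-(benzyloxy)-6,7,8-trimethoxy-4-oxo-4H-chromene-2-carbaldehyde
Product: 12 5-(benzyloxy)-2-ethynyl-6,7,8-trimethoxy-4H-chromen-4-one
Conditions: dimethyl (1-diazo-2-oxopropyl)phosphonate, K2CO3, MeOH–THF, 0 °C → rt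
Reagents that add atoms: dimethyl (1-diazo-2-oxopropyl)phosphonate, COP(=O)(OC)C(=[N+]=[N-])C(C)=O
Why: Ohira–Bestmann modification of the Seyferth–Gilbert homologation, in which methanolysis frees the diazomethylphosphonate anion, this olefinates the non-enolisable aldehyde, and the diazoalkene loses N2 with a 1,2-hydrogen shift to give the terminal alkyne at a temperature where the pyranone should resist carbonate.

Step 9
Reactants: 13 methyl vinyl ether; 14 chromium hexacarbonyl
Product: 17 tetramethylammonium pentacarbonyl(2-methoxy-1-oxidoprop-2-en-1-ylidene)chromate, via 1-methoxyvinyllithium 15 (not isolated), via lithium acylchromate 16 (not isolated)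
Conditions: t-BuLi, THF, −78 → 0 °C; Cr(CO)6, Et2O–THF, 0 °C → rt; then Me4NBr, H2O
Reagents that add atoms: tetramethylammonium bromide, C[N+](C)(C)C.[Br-]
Why: Fischer synthesis of an acylmetalate, in which α-deprotonation of the enol ether gives the vinyllithium, this adds to a CO ligand of Cr(CO)6, and cation metathesis delivers the storable tetramethylammonium salt.

Step 10
Reactants: 17 tetramethylammonium pentacarbonyl(2-methoxy-1-oxidoprop-2-en-1-ylidene)chromate
Product: 19 pentacarbonyl[(benzyloxy)(1-methoxyvinyl)carbene]chromium, via acetoxycarbene complex 18 (not isolated)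
Conditions: AcBr, CH2Cl2, −40 °C; then BnOH, −40 °C → rt
Reagents that add atoms: benzyl alcohol, OCc1ccccc1
Why: O-Acylation of the acylchromate gives a highly electrophilic acyloxycarbene complex whose acetate is displaced at the carbene carbon by benzyl alcohol (addition–elimination), the usual entry to alkoxycarbene complexes that direct O-alkylation does not reach.

Step 11
Reactants: 12 5-(benzyloxy)-2-ethynyl-6,7,8-trimethoxy-4H-chromen-4-one; 19 pentacarbonyl[(benzyloxy)(1-methoxyvinyl)carbene]chromium
Product: 21 5-(benzyloxy)-2-[5-(benzyloxy)-2-hydroxy-4-methoxyphenyl]-6,7,8-trimethoxy-4H-chromen-4-one, via tricarbonylchromium arene complex 20 (not isolated)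
Conditions: 19 (1.5 equiv), THF (0.05 M), 50 °C, Ar, dark; then air, EtOAc, rt, daylight
Reagents that add atoms: none
Why: Thermal loss of one cis CO from 19 opens a site for the alkyne, which inserts into the Cr=C bond to give a vinylcarbene, and CO insertion then gives a chromium-bound dienylketene. Ring B closes by 6π-electrocyclisation of this dienylketene (ketene carbon, derived from CO, onto the vinyl CH2 carbon), and tautomerisation of the cyclohexadienone gives the phenol as its Cr(CO)3 complex 20, which air and light demetalate. The closest known reaction is the Dötz benzannulation of alkenyl Fischer carbene complexes with terminal alkynes, for which α-oxygenated alkenyl complexes and acceptor-substituted alkynes are each established partners. No stereocentre is formed. The step needs one sense of alkyne insertion, and the terminal alkyne secures it by placing its hydrogen next to the carbene carbon (C6′–C5′) and the bulky chromonyl group next to the CO-derived carbon, so that C1′ lies ortho to the 2′-OH. It also needs phenol formation to prevail over five-membered-ring products, which an alkenyl (not aryl) chromium carbene in THF at moderate dilution favours.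

Step 12
Reactants: 21 5-(benzyloxy)-2-[5-(benzyloxy)-2-hydroxy-4-methoxyphenyl]-6,7,8-trimethoxy-4H-chromen-4-one
Product: 22 2-(2,5-dihydroxy-4-methoxyphenyl)-5-hydroxy-6,7,8-trimethoxy-4H-chromen-4-one
Conditions: H2 (1 atm), 10% Pd/C, EtOAc–MeOH, rt; filtration and concentration under N2
Reagents that add atoms: none
Why: Heterogeneous catalytic hydrogenolysis should cleave both O–CH2Ph bonds, at O-5 and O-5′, while the flavone C2=C3 bond and the methyl ethers normally survive at 1 atm and room temperature.

Compound list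
1 | 2,6-dimethoxy-1,4-benzoquinone | COC1=CC(=O)C=C(OC)C1=O | starting material
2 | 3,5-dimethoxybenzene-1,2,4-triyl triacetate | COc1cc(OC(C)=O)c(OC(C)=O)c(OC)c1OC(C)=O | intermediate
3 | 3,5-dimethoxybenzene-1,2,4-triol (present as its sodium salt) | COc1cc(O)c(O)c(OC)c1O | intermediate (not isolated)
4 | pentamethoxybenzene | COc1cc(OC)c(OC)c(OC)c1OC | intermediate
5 | 1-(2-hydroxy-3,4,5,6-tetramethoxyphenyl)ethan-1-one | CC(=O)c1c(O)c(OC)c(OC)c(OC)c1OC | intermediate
6 | 1-(2,6-dihydroxy-3,4,5-trimethoxyphenyl)ethan-1-one | CC(=O)c1c(O)c(OC)c(OC)c(OC)c1O | intermediate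
7 | 1-[2-(benzyloxy)-6-hydroxy-3,4,5-trimethoxyphenyl]ethan-1-one | CC(=O)c1c(O)c(OC)c(OC)c(OC)c1OCc1ccccc1 | intermediate
8 | ethyl diethoxyacetate | CCOC(=O)C(OCC)OCC | starting material
9 | 1-[2-(benzyloxy)-6-hydroxy-3,4,5-trimethoxyphenyl]-4,4-diethoxybutane-1,3-dione | CCOC(OCC)C(=O)CC(=O)c1c(O)c(OC)c(OC)c(OC)c1OCc1ccccc1 | intermediate
10 | 5-(benzyloxy)-2-(diethoxymethyl)-6,7,8-trimethoxy-4H-chromen-4-one | CCOC(OCC)c1cc(=O)c2c(OCc3ccccc3)c(OC)c(OC)c(OC)c2o1 | intermediate (not isolated)
11 | 5-(benzyloxy)-6,7,8-trimethoxy-4-oxo-4H-chromene-2-carbaldehyde | O=Cc1cc(=O)c2c(OCc3ccccc3)c(OC)c(OC)c(OC)c2o1 | intermediate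
12 | 5-(benzyloxy)-2-ethynyl-6,7,8-trimethoxy-4H-chromen-4-one | C#Cc1cc(=O)c2c(OCc3ccccc3)c(OC)c(OC)c(OC)c2o1 | intermediate
13 | methyl vinyl ether | C=COC | starting material
14 | chromium hexacarbonyl | [C-]#[O+].[C-]#[O+].[C-]#[O+].[C-]#[O+].[C-]#[O+].[C-]#[O+].[Cr] | starting material
15 | 1-methoxyvinyllithium | [Li]C(=C)OC | intermediate (not isolated)
16 | lithium pentacarbonyl(2-methoxy-1-oxidoprop-2-en-1-ylidene)chromate | C=C(OC)C([O-])=[Cr](=C=O)(=C=O)(=C=O)(=C=O)=C=O.[Li+] | intermediate (not isolated)
17 | tetramethylammonium pentacarbonyl(2-methoxy-1-oxidoprop-2-en-1-ylidene)chromate | C=C(OC)C([O-])=[Cr](=C=O)(=C=O)(=C=O)(=C=O)=C=O.C[N+](C)(C)C | intermediate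
18 | pentacarbonyl[(acetyloxy)(1-methoxyvinyl)carbene]chromium | C=C(OC)C(OC(C)=O)=[Cr](=C=O)(=C=O)(=C=O)(=C=O)=C=O | intermediate (not isolated)
19 | pentacarbonyl[(benzyloxy)(1-methoxyvinyl)carbene]chromium | C=C(OC)C(OCc1ccccc1)=[Cr](=C=O)(=C=O)(=C=O)(=C=O)=C=O | intermediate
20 | tricarbonyl(η6-arene)chromium complex of 21, chromium bound to ring B (drawn as two fragments) | COc1cc(O)c(-c2cc(=O)c3c(OCc4ccccc4)c(OC)c(OC)c(OC)c3o2)cc1OCc1ccccc1.O=C=[Cr](=C=O)=C=O | intermediate (not isolated)
21 | 5-(benzyloxy)-2-[5-(benzyloxy)-2-hydroxy-4-methoxyphenyl]-6,7,8-trimethoxy-4H-chromen-4-one | COc1cc(O)c(-c2cc(=O)c3c(OCc4ccccc4)c(OC)c(OC)c(OC)c3o2)cc1OCc1ccccc1 | intermediate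
22 | 2-(2,5-dihydroxy-4-methoxyphenyl)-5-hydroxy-6,7,8-trimethoxy-4H-chromen-4-one | COc1cc(O)c(-c2cc(=O)c3c(O)c(OC)c(OC)c(OC)c3o2)cc1O | target

Total step count: 12. Longest linear sequence: 10 steps (steps 1 to 8, then 11 and 12); the carbene complex is made in a 2-step side branch (steps 9 and 10).

Steps most likely to fail

Step 11. The alkyne is conjugated to the pyranone and therefore electron-poor, so insertion into the Cr=C bond may be slow; the carbene complex could then decompose, or the alkyne oligomerise, before benzannulation, and the sense of insertion could erode. The fallback gives up the annulation and brings ring B in intact by the chalcone route. It sets out from 7 and returns at 22. Commercial 2-methoxybenzene-1,4-diol is dibenzylated (BnBr, K2CO3, DMF) to 1,4-bis(benzyloxy)-2-methoxybenzene F1. Vilsmeier–Haack formylation para to the methoxy group (POCl3, DMF) gives 2,5-bis(benzyloxy)-4-methoxybenzaldehyde F2. Claisen–Schmidt condensation of F2 with acetophenone 7 (KOH, EtOH) should give (E)-1-[2-(benzyloxy)-6-hydroxy-3,4,5-trimethoxyphenyl]-3-[2,5-bis(benzyloxy)-4-methoxyphenyl]prop-2-en-1-one F3. Oxidative cyclisation (I2 cat., DMSO, 110 °C) gives 5-(benzyloxy)-2-[2,5-bis(benzyloxy)-4-methoxyphenyl]-6,7,8-trimethoxy-4H-chromen-4-one F4, and hydrogenolysis (H2, Pd/C) of its three benzyl ethers gives 22.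

Step 8. Methoxide or carbonate may attack the pyranone ring, or methanol may add in conjugate fashion to the newly formed acceptor-substituted enyne. The fallback avoids methanol and carbonate by olefination and elimination. It sets out from 11 and returns at 12. Wittig bromomethylenation (Ph3PCH2Br bromide, KOt-Bu, THF, −78 °C) should give mainly (Z)-5-(benzyloxy)-2-(2-bromoethenyl)-6,7,8-trimethoxy-4H-chromen-4-one F5. Anti-elimination of HBr with Bu4NF·3H2O in DMF then gives 12.

Step 7. The peri benzyl ether may be lost, or the acetal next to the electron-poor C2 may hydrolyse incompletely, under the aqueous acid. The fallback reaches the aldehyde by oxidation level adjustment and needs no aqueous acid. It sets out from 7 and returns at 11. Claisen condensation with diethyl oxalate (NaOEt, EtOH–THF) gives ethyl 4-[2-(benzyloxy)-6-hydroxy-3,4,5-trimethoxyphenyl]-2,4-dioxobutanoate F6. Cyclodehydration (p-TsOH cat., EtOH, reflux) gives ethyl 5-(benzyloxy)-6,7,8-trimethoxy-4-oxo-4H-chromene-2-carboxylate F7. Chemoselective ester reduction (NaBH4, MeOH–THF, 0 °C) gives 5-(benzyloxy)-2-(hydroxymethyl)-6,7,8-trimethoxy-4H-chromen-4-one F8, and Dess–Martin oxidation (CH2Cl2, rt) gives 11.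

Further compounds
F1 | step 11 | 1,4-bis(benzyloxy)-2-methoxybenzene | COc1cc(OCc2ccccc2)ccc1OCc1ccccc1
F2 | step 11 | 2,5-bis(benzyloxy)-4-methoxybenzaldehyde | COc1cc(OCc2ccccc2)c(C=O)cc1OCc1ccccc1
F3 | step 11 | (E)-1-[2-(benzyloxy)-6-hydroxy-3,4,5-trimethoxyphenyl]-3-[2,5-bis(benzyloxy)-4-methoxyphenyl]prop-2-en-1-one | COc1cc(OCc2ccccc2)c(/C=C/C(=O)c2c(O)c(OC)c(OC)c(OC)c2OCc2ccccc2)cc1OCc1ccccc1
F4 | step 11 | 5-(benzyloxy)-2-[2,5-bis(benzyloxy)-4-methoxyphenyl]-6,7,8-trimethoxy-4H-chromen-4-one | COc1cc(OCc2ccccc2)c(-c2cc(=O)c3c(OCc4ccccc4)c(OC)c(OC)c(OC)c3o2)cc1OCc1ccccc1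
F5 | step 8 | (Z)-5-(benzyloxy)-2-(2-bromoethenyl)-6,7,8-trimethoxy-4H-chromen-4-one | Br/C=C\c1cc(=O)c2c(OCc3ccccc3)c(OC)c(OC)c(OC)c2o1
F6 | step 7 | ethyl 4-[2-(benzyloxy)-6-hydroxy-3,4,5-trimethoxyphenyl]-2,4-dioxobutanoate | CCOC(=O)C(=O)CC(=O)c1c(O)c(OC)c(OC)c(OC)c1OCc1ccccc1
F7 | step 7 | ethyl 5-(benzyloxy)-6,7,8-trimethoxy-4-oxo-4H-chromene-2-carboxylate | CCOC(=O)c1cc(=O)c2c(OCc3ccccc3)c(OC)c(OC)c(OC)c2o1
F8 | step 7 | 5-(benzyloxy)-2-(hydroxymethyl)-6,7,8-trimethoxy-4H-chromen-4-one | OCc1cc(=O)c2c(OCc3ccccc3)c(OC)c(OC)c(OC)c2o1
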